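**Plan**
- Cuts: the side chain at C12–C13 (B-alkyl Suzuki–Miyaura coupling with a bromobutenolide) and at C11 (vinyl carbinol from the C9 ketone via the 9,11-epoxide); then ring A at C1–C2 and C4–C5 in one annulation; last ring B at C5–C6 and C9–C10 (Diels–Alder).
- Forward: ring B first (enantioselective Diels–Alder, then C6 oxidation); ring A is annulated onto it in one flask from 3-bromo-3-methylbutan-2-one; then redox adjustment and the C9 side chain.
- Enabling feature: in ring B, C5 is α to the C6 carbonyl (C7=C8 blocks the other α-carbon) and the formyl carbon C1 sits on quaternary C10, 1,3 to C5. The dienol silane is alkylated at C5 by the tertiary α-keto radical (C4–C5), and the new methyl ketone then condenses with the aldehyde (C1–C2).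
- Stereochemistry: C10 from the catalyst-controlled Diels–Alder; C5 and C8 by base equilibration (trans fusion, equatorial methyl); C3 and C6 by substrate-controlled hydride delivery; C9 by α-face epoxidation of the exocyclic alkene.

Key step: step 6

Remarks on the chemistry:
(a) Atom numbers follow the labdane skeleton of the target: ring A = C1–C5 and C10, ring B = C5–C10, side chain C11–C16, C17 = methyl on C8. α is the face opposite to the C10 methyl group.
(b) The (S)-oxazaborolidinium catalyst is assumed to give the (1S) adduct 4; if the sense turns out opposite, its commercially available enantiomer is used.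
(c) The silyloxy-bearing carbon in 4–11 is drawn as the endo isomer; its configuration does not matter because it becomes the C9 carbonyl in step 7.

**Step 1**
Reactants: 1 (E)-2-methylbut-2-enal
Product: 2 tert-butyl{[(1E)-2-methylbuta-1,3-dien-1-yl]oxy}dimethylsilane
Conditions: TBSOTf, Et3N, Et2O, 0 °C to rt
Reagents that add atoms: tert-butyldimethylsilyl trifluoromethanesulfonate, CC(C)(C)[Si](C)(C)OS(=O)(=O)C(F)(F)F
Why: Silyl triflate activation and γ-deprotonation by the amine (vinylogous soft enolisation, silyl dienol ether formation) should give the diene with the silyloxy group on the outside (1E), the geometry that can reach the s-cis conformation needed in step 2; no stereocentre is formed.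

**Step 2**
Reactants: 2 tert-butyl{[(1E)-2-methylbuta-1,3-dien-1-yl]oxy}dimethylsilane; 3 2-methylprop-2-enal (methacrolein)
Product: 4 (1S,2R)-2-[(tert-butyldimethylsilyl)oxy]-1,3-dimethylcyclohex-3-ene-1-carbaldehyde
Conditions: (S)-o-tolyl-oxazaborolidine from (S)-α,α-diphenylprolinol, activated with HNTf2 (10 mol %), CH2Cl2, −78 °C
Reagents that add atoms: none
Why: In this catalytic enantioselective Diels–Alder reaction the silyloxy donor makes the CH2 terminus of 2 nucleophilic, so it joins the CH2 of methacrolein while the silyloxy carbon joins the quaternary carbon (future C5–C6 and C9–C10 bonds); the protonated oxazaborolidine binds the aldehyde and blocks one face, which sets the quaternary centre (future C10) as S, and endo approach puts the silyloxy group cis to the formyl group.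

**Step 3**
Reactants: 4 (1S,2R)-2-[(tert-butyldimethylsilyl)oxy]-1,3-dimethylcyclohex-3-ene-1-carbaldehyde
Product: 5 tert-butyl{[(1R,6S)-6-(dimethoxymethyl)-2,6-dimethylcyclohex-2-en-1-yl]oxy}dimethylsilane
Conditions: Me3SiOMe, Me3SiOTf (5 mol %), CH2Cl2, −78 °C
Reagents that add atoms: methoxytrimethylsilane, CO[Si](C)(C)C
Why: Lewis-acid-catalysed acetalisation with the silyl methyl ether should mask the hindered, non-enolisable aldehyde at a temperature low enough to spare the allylic silyl ether; no stereocentre is affected.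

**Step 4**
Reactants: 5 tert-butyl{[(1R,6S)-6-(dimethoxymethyl)-2,6-dimethylcyclohex-2-en-1-yl]oxy}dimethylsilane
Product: 6 (4R,5S)-4-[(tert-butyldimethylsilyl)oxy]-5-(dimethoxymethyl)-3,5-dimethylcyclohex-2-en-1-one
Conditions: Rh2(cap)4 (dirhodium tetrakis(caprolactamate), 1 mol %), t-BuOOH, K2CO3, CH2Cl2, rt
Reagents that add atoms: tert-butyl hydroperoxide, CC(C)(C)OO
Why: Allylic C–H oxidation by tert-butylperoxy radicals should occur at the ring CH2 next to the CH end of the trisubstituted alkene, as in 1-methylcyclohexene, giving the β-methyl enone with the carbonyl at the future C6, while the silyloxy-bearing C–H is shielded by the silyl group and the quaternary neighbour.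

**Step 5**
Reactants: 6 (4R,5S)-4-[(tert-butyldimethylsilyl)oxy]-5-(dimethoxymethyl)-3,5-dimethylcyclohex-2-en-1-one
Product: 7 (5R,6S)-2,5-bis[(tert-butyldimethylsilyl)oxy]-6-(dimethoxymethyl)-4,6-dimethylcyclohexa-1,3-diene
Conditions: LiN(i-Pr)2, THF, −78 °C; then TBSCl, DMPU, −78 to 0 °C
Reagents that add atoms: tert-butyldimethylsilyl chloride, CC(C)(C)[Si](C)(C)Cl
Why: Kinetic α′-deprotonation can occur only at the ring CH2 (future C5) because the other α-carbon is vinylic, and O-silylation of the cross-conjugated dienolate (silyl enol ether formation) should give the 2-silyloxy diene regiospecifically without touching the two stereocentres.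

**Step 6**
Reactants: 7 (5R,6S)-2,5-bis[(tert-butyldimethylsilyl)oxy]-6-(dimethoxymethyl)-4,6-dimethylcyclohexa-1,3-diene; 8 3-bromo-3-methylbutan-2-one
Product: 11 9α-hydroxy-4,4,8,10β-tetramethyl-5αH-decal-1,7-diene-3,6-dione, via diketone acetal 9 (not isolated), via keto aldehyde 10 (not isolated)
Conditions: 8 (2 equiv), fac-Ir(ppy)3 (1 mol %), 2,6-lutidine, MeCN, blue LEDs, rt; then 3 M aq HCl, THF, 50 °C (same flask)
Reagents that add atoms: none
Why: The excited iridium photocatalyst reduces the tertiary C–Br bond of 8 to an electrophilic α-keto radical, which adds to C5, the open CH terminus of the dienol silane; the silyloxy-stabilised allyl radical is oxidised by the tetravalent iridium species and desilylated back to the C6 enone (bond C4–C5, C4 arriving with both methyl groups), and aqueous acid then unmasks the C1 aldehyde on C10, with which the C3 methyl ketone, enolisable only towards C2 because C4 is quaternary, condenses (bond C1–C2, then loss of water). The closest known reaction types are the photoredox α-alkylation of enol silanes with α-bromo ketones to 1,4-diketones and the aldol half of a Robinson annulation, run here as one (3+3) annulation in which the radical step takes the place of the Michael step. Ring A is closed by a 6-(enolexo)-exo-trig aldol addition followed by dehydration, the ring enforcing the cis C1=C2 geometry. The only new stereocentre, C5, is α to the C6 carbonyl and therefore under thermodynamic control (H-5 trans to the C10 methyl group, secured in step 8), while C10 is carried through unchanged. The step needs site selectivity for C5 over C8 in the radical addition, secured because attack at the unsubstituted terminus gives the oxygen-stabilised allyl radical, and chemoselectivity in the aldol event, secured because the non-enolisable aldehyde is far more electrophilic than the conjugated C6 ketone and a six-membered ring results.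

**Step 7**
Reactants: 11 9α-hydroxy-4,4,8,10β-tetramethyl-5αH-decal-1,7-diene-3,6-dione
Product: 12 4,4,8,10β-tetramethyl-5αH-decal-1,7-diene-3,6,9-trione
Conditions: Dess–Martin periodinane, NaHCO3, CH2Cl2, 0 °C to rt
Reagents that add atoms: none
Why: Dess–Martin oxidation should convert the hindered allylic secondary alcohol into the C9 ketone under buffered conditions that leave both enones alone, removing the one stereocentre of uncontrolled configuration.

**Step 8**
Reactants: 12 4,4,8,10β-tetramethyl-5αH-decal-1,7-diene-3,6,9-trione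
Product: 14 4,4,8α,10β-tetramethyl-5αH-decalin-3,6,9-trione, via 8-epi-trione 13 (not isolated)
Conditions: H2 (1 atm), Pd/C, EtOAc, rt; then K2CO3 (cat.), MeOH, rt
Reagents that add atoms: none
Why: Heterogeneous hydrogenation should saturate both conjugated C=C bonds without touching the ketones, and the carbonate then equilibrates the two enolisable stereocentres: C8 (α to the C9 ketone) to the equatorial 8α-methyl isomer that avoids a 1,3-diaxial clash with the C10 methyl group, and C5 (α to the C6 ketone) to the trans ring fusion.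

**Step 9**
Reactants: 14 4,4,8α,10β-tetramethyl-5αH-decalin-3,6,9-trione
Product: 15 3β,6β-dihydroxy-4,4,8α,10β-tetramethyl-5αH-decalin-9-one
Conditions: NaBH4, MeOH–CH2Cl2, −40 to −10 °C
Reagents that add atoms: none
Why: Borohydride reduction should discriminate on steric grounds, leaving the C9 carbonyl (flanked by quaternary C10 and tertiary C8, like the hindered carbonyl of 2,6,6-trimethylcyclohex-2-ene-1,4-dione) while reducing C3 by axial attack to the equatorial 3β-alcohol and C6 from the open α-face, the β-face being blocked by the axial methyl groups on C4 and C10, to the axial 6β-alcohol.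

**Step 10**
Reactants: 15 3β,6β-dihydroxy-4,4,8α,10β-tetramethyl-5αH-decalin-9-one
Product: 16 3β-[(tert-butyldimethylsilyl)oxy]-6β-hydroxy-4,4,8α,10β-tetramethyl-5αH-decalin-9-one
Conditions: TBSOTf (1.1 equiv), 2,6-lutidine, CH2Cl2, −78 °C
Reagents that add atoms: tert-butyldimethylsilyl trifluoromethanesulfonate, CC(C)(C)[Si](C)(C)OS(=O)(=O)C(F)(F)F
Why: Silyl ether formation with one equivalent of silyl triflate at low temperature should take only the equatorial 3β-hydroxyl, because the 6β-hydroxyl is 1,3-diaxial to two methyl groups.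

**Step 11**
Reactants: 16 3β-[(tert-butyldimethylsilyl)oxy]-6β-hydroxy-4,4,8α,10β-tetramethyl-5αH-decalin-9-one
Product: 17 3β-[(tert-butyldimethylsilyl)oxy]-4,4,8α,10β-tetramethyl-9-methylidene-5αH-decalin-6β-ol
Conditions: Ph3PCH3Br, KOt-Bu (excess), toluene, 90 °C
Reagents that add atoms: methyltriphenylphosphonium bromide, C[P+](c1ccccc1)(c1ccccc1)c1ccccc1.[Br-]
Why: Wittig methylenation with the small non-stabilised ylide at elevated temperature should convert the hindered C9 ketone into the exocyclic alkene, the excess ylide compensating for formation of the C6 alkoxide; C8 is already the thermodynamic epimer and no new stereocentre arises.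

**Step 12**
Reactants: 17 3β-[(tert-butyldimethylsilyl)oxy]-4,4,8α,10β-tetramethyl-9-methylidene-5αH-decalin-6β-ol
Product: 18 9α,11-epoxy-3β-[(tert-butyldimethylsilyl)oxy]-4,4,8α,10β-tetramethyl-9-methyl-5αH-decalin-6β-ol (spiro-oxirane at C9 with oxygen on the α-face)
Conditions: mCPBA, NaHCO3, CH2Cl2, 0 °C
Reagents that add atoms: 3-chloroperbenzoic acid, OOC(=O)c1cccc(Cl)c1
Why: Peracid epoxidation (Prilezhaev reaction) of the 1,1-disubstituted alkene should occur from the α-face, anti to the axial C10 methyl group on the adjacent carbon, which places the oxygen α on C9 and sets the C9 stereocentre.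

**Step 13**
Reactants: 18 9α,11-epoxy-3β-[(tert-butyldimethylsilyl)oxy]-4,4,8α,10β-tetramethyl-9-methyl-5αH-decalin-6β-ol
Product: 19 3β-[(tert-butyldimethylsilyl)oxy]-9β-ethenyl-4,4,8α,10β-tetramethyl-5αH-decalin-6β,9α-diol
Conditions: Me3S+ I−, n-BuLi (excess), THF, −10 °C to rt
Reagents that add atoms: trimethylsulfonium iodide, C[S+](C)C.[I-]
Why: The sulfonium ylide should open the epoxide at its CH2 terminus (C11), and the resulting β-alkoxy sulfonium salt eliminates dimethyl sulfide under the excess base to give the one-carbon homologated allylic alcohol (epoxide to allylic alcohol homologation), so C9 keeps its configuration (9α-OH, vinyl β).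

**Step 14**
Reactants: 19 3β-[(tert-butyldimethylsilyl)oxy]-9β-ethenyl-4,4,8α,10β-tetramethyl-5αH-decalin-6β,9α-diol
Product: 20 6β-acetoxy-3β-[(tert-butyldimethylsilyl)oxy]-9β-ethenyl-4,4,8α,10β-tetramethyl-5αH-decalin-9α-ol
Conditions: Ac2O, DMAP, pyridine, 50 °C
Reagents that add atoms: acetic anhydride, CC(=O)OC(C)=O
Why: Nucleophile-catalysed acetylation should esterify the only secondary hydroxyl, the axial 6β-OH, while the tertiary 9α-hydroxyl does not react under these conditions.

**Step 15**
Reactants: 20 6β-acetoxy-3β-[(tert-butyldimethylsilyl)oxy]-9β-ethenyl-4,4,8α,10β-tetramethyl-5αH-decalin-9α-ol; 21 3-bromofuran-2(5H)-one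
Product: 23 6β-acetoxy-3β-[(tert-butyldimethylsilyl)oxy]-9α-hydroxy-8α-methyl-labd-13-en-16,15-olide, via alkylborane 22 (not isolated)
Conditions: 9-BBN, THF, rt to 40 °C; then 21, Pd(dppf)Cl2 (5 mol %), AsPh3, Cs2CO3, DMF–H2O, rt
Reagents that add atoms: none
Why: Anti-Markovnikov hydroboration of the vinyl group puts boron on C12, and the B-alkyl Suzuki–Miyaura coupling with the α-bromobutenolide (oxidative addition of zerovalent palladium, base-assisted transmetalation, reductive elimination) should form the C12–C13 bond and deliver the butenolide in its final oxidation state; no stereocentre is formed.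

**Step 16**
Reactants: 23 6β-acetoxy-3β-[(tert-butyldimethylsilyl)oxy]-9α-hydroxy-8α-methyl-labd-13-en-16,15-olide
Product: 24 (3S,5S,6R,8R,9R,10S)-6β-acetoxy-3β,9α-dihydroxy-8α-methyl-labd-13-en-16,15-olide (CNP0513254.1)
Conditions: HF·pyridine, THF, 0 °C to rt
Reagents that add atoms: none
Why: Fluoride-mediated desilylation should free the 3β-hydroxyl without touching the acetate, the tertiary alcohol or the butenolide.

**Compound list**
1 | (E)-2-methylbut-2-enal (tiglaldehyde) | C/C=C(\C)C=O | starting material
2 | tert-butyl{[(1E)-2-methylbuta-1,3-dien-1-yl]oxy}dimethylsilane | C=C/C(C)=C/O[Si](C)(C)C(C)(C)C | intermediate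
3 | 2-methylprop-2-enal (methacrolein) | CC(=C)C=O | starting material
4 | (1S,2R)-2-[(tert-butyldimethylsilyl)oxy]-1,3-dimethylcyclohex-3-ene-1-carbaldehyde | C1C=C(C)[C@@H](O[Si](C)(C)C(C)(C)C)[C@@](C)(C=O)C1 | intermediate
5 | tert-butyl{[(1R,6S)-6-(dimethoxymethyl)-2,6-dimethylcyclohex-2-en-1-yl]oxy}dimethylsilane | C1C=C(C)[C@@H](O[Si](C)(C)C(C)(C)C)[C@@](C)(C(OC)OC)C1 | intermediate
6 | (4R,5S)-4-[(tert-butyldimethylsilyl)oxy]-5-(dimethoxymethyl)-3,5-dimethylcyclohex-2-en-1-one | O=C1C=C(C)[C@@H](O[Si](C)(C)C(C)(C)C)[C@@](C)(C(OC)OC)C1 | intermediate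
7 | (5R,6S)-2,5-bis[(tert-butyldimethylsilyl)oxy]-6-(dimethoxymethyl)-4,6-dimethylcyclohexa-1,3-diene | CC(C)(C)[Si](C)(C)OC=1C=C(C)[C@@H](O[Si](C)(C)C(C)(C)C)[C@@](C)(C(OC)OC)C=1 | intermediate
8 | 3-bromo-3-methylbutan-2-one | CC(=O)C(C)(C)Br | starting material
9 | (4R,5S,6R)-4-[(tert-butyldimethylsilyl)oxy]-5-(dimethoxymethyl)-3,5-dimethyl-6-(2-methyl-3-oxobutan-2-yl)cyclohex-2-en-1-one (diketone acetal) | O=C1C=C(C)[C@@H](O[Si](C)(C)C(C)(C)C)[C@@](C)(C(OC)OC)[C@@H]1C(C)(C)C(C)=O | intermediate
10 | (1S,2R,6R)-2-hydroxy-1,3-dimethyl-6-(2-methyl-3-oxobutan-2-yl)-5-oxocyclohex-3-ene-1-carbaldehyde (keto aldehyde) | O=C1C=C(C)[C@@H](O)[C@@](C)(C=O)[C@@H]1C(C)(C)C(C)=O | intermediate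
11 | 9α-hydroxy-4,4,8,10β-tetramethyl-5αH-decal-1,7-diene-3,6-dione | O=C1C=C(C)[C@@H](O)[C@@]2(C)C=CC(=O)C(C)(C)[C@H]12 | intermediate
12 | 4,4,8,10β-tetramethyl-5αH-decal-1,7-diene-3,6,9-trione | O=C1C=C(C)C(=O)[C@@]2(C)C=CC(=O)C(C)(C)[C@H]12 | intermediate
13 | 4,4,8β,10β-tetramethyl-5αH-decalin-3,6,9-trione (8-epi-trione, kinetic hydrogenation product) | O=C1C[C@H](C)C(=O)[C@@]2(C)CCC(=O)C(C)(C)[C@H]12 | intermediate
14 | 4,4,8α,10β-tetramethyl-5αH-decalin-3,6,9-trione | O=C1C[C@@H](C)C(=O)[C@@]2(C)CCC(=O)C(C)(C)[C@H]12 | intermediate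
15 | 3β,6β-dihydroxy-4,4,8α,10β-tetramethyl-5αH-decalin-9-one | O[C@@H]1C[C@@H](C)C(=O)[C@@]2(C)CC[C@H](O)C(C)(C)[C@H]12 | intermediate
16 | 3β-[(tert-butyldimethylsilyl)oxy]-6β-hydroxy-4,4,8α,10β-tetramethyl-5αH-decalin-9-one | O[C@@H]1C[C@@H](C)C(=O)[C@@]2(C)CC[C@H](O[Si](C)(C)C(C)(C)C)C(C)(C)[C@H]12 | intermediate
17 | 3β-[(tert-butyldimethylsilyl)oxy]-4,4,8α,10β-tetramethyl-9-methylidene-5αH-decalin-6β-ol | O[C@@H]1C[C@@H](C)C(=C)[C@@]2(C)CC[C@H](O[Si](C)(C)C(C)(C)C)C(C)(C)[C@H]12 | intermediate
18 | 9α,11-epoxy-3β-[(tert-butyldimethylsilyl)oxy]-4,4,8α,10β-tetramethyl-9-methyl-5αH-decalin-6β-ol (spiro-oxirane, O on the α-face) | O[C@@H]1C[C@@H](C)[C@]3(CO3)[C@@]2(C)CC[C@H](O[Si](C)(C)C(C)(C)C)C(C)(C)[C@H]12 | intermediate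
19 | 3β-[(tert-butyldimethylsilyl)oxy]-9β-ethenyl-4,4,8α,10β-tetramethyl-5αH-decalin-6β,9α-diol | O[C@@H]1C[C@@H](C)[C@](O)(C=C)[C@@]2(C)CC[C@H](O[Si](C)(C)C(C)(C)C)C(C)(C)[C@H]12 | intermediate
20 | 6β-acetoxy-3β-[(tert-butyldimethylsilyl)oxy]-9β-ethenyl-4,4,8α,10β-tetramethyl-5αH-decalin-9α-ol | CC(=O)O[C@@H]1C[C@@H](C)[C@](O)(C=C)[C@@]2(C)CC[C@H](O[Si](C)(C)C(C)(C)C)C(C)(C)[C@H]12 | intermediate
21 | 3-bromofuran-2(5H)-one | O=C1OCC=C1Br | starting material
22 | 9-[2-(6β-acetoxy-3β-silyloxy-9α-hydroxy-decalin-9β-yl)ethyl]-9-borabicyclo[3.3.1]nonane (alkylborane from 20) | CC(=O)O[C@@H]1C[C@@H](C)[C@](O)(CCB3C4CCCC3CCC4)[C@@]2(C)CC[C@H](O[Si](C)(C)C(C)(C)C)C(C)(C)[C@H]12 | intermediate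
23 | 6β-acetoxy-3β-[(tert-butyldimethylsilyl)oxy]-9α-hydroxy-8α-methyl-labd-13-en-16,15-olide | CC(=O)O[C@@H]1C[C@@H](C)[C@](O)(CCC2=CCOC2=O)[C@@]2(C)CC[C@H](O[Si](C)(C)C(C)(C)C)C(C)(C)[C@H]12 | intermediate
24 | (3S,5S,6R,8R,9R,10S)-6β-acetoxy-3β,9α-dihydroxy-8α-methyl-labd-13-en-16,15-olide (CNP0513254.1) | CC(=O)O[C@@H]1C[C@@H](C)[C@](O)(CCC2=CCOC2=O)[C@@]2(C)CC[C@H](O)C(C)(C)[C@H]12 | target

Total step count: 16. Longest linear sequence: 16 steps (from 1; building blocks 3, 8 and 21 are commercial).

**Steps most likely to fail**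

Step 6. Addition of the tertiary radical to the congested C5 terminus may lag behind its reduction to the enolate, and the acid-induced closure may stall at the aldol stage. The fallback separates the two bond formations and uses a silicon-tethered oxidative enolate heterocoupling. It sets out from enone 6. 3-Methylbutan-2-one would be converted with Me3SiCl, NaI and Et3N into trimethyl[(3-methylbut-2-en-2-yl)oxy]silane F1, and MeLi would release its more substituted lithium enolate. The lithium dienolate of 6 (LiN(i-Pr)2) would be silylated with excess Me2SiCl2 and then combined with that enolate to give the mixed dimethylsilyl bis-enol ether {[(5R,6S)-5-[(tert-butyldimethylsilyl)oxy]-6-(dimethoxymethyl)-4,6-dimethylcyclohexa-1,3-dien-2-yl]oxy}dimethyl[(3-methylbut-2-en-2-yl)oxy]silane F2. Oxidation with (NH4)2Ce(NO3)6 and NaHCO3 in MeCN at −10 °C should join C4 to C5 within the tether and give diketone acetal 9, now isolated. Treatment of 9 with aqueous HCl in THF, as in the second half of step 6, comes back to the route at 11.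

Step 9. The C9 carbonyl may be reduced along with C3 and C6, or C6 may react too slowly to be separated from it. The fallback reduces before hydrogenating, while C3 and C6 are still the accessible enone carbonyls. It sets out from 12. Luche reduction (NaBH4, CeCl3·7H2O, MeOH, −78 °C) should give 3β,6β-dihydroxy-4,4,8,10β-tetramethyl-5αH-decal-1,7-dien-9-one F3, the C9 carbonyl staying as the hindered enone. Hydrogenation (H2, Pd/C) would then give 3β,6β-dihydroxy-4,4,8β,10β-tetramethyl-5αH-decalin-9-one F4, and K2CO3 in MeOH epimerises C8 to come back to the route at 15.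

Step 11. Addition of the ylide to the C9 carbonyl, which sits between a quaternary and a tertiary carbon, may be too slow and give way to enolisation towards C8. The fallback is a two-stage Peterson olefination with a non-basic organocerium reagent. It sets out from 16. Me3SiCH2Li with CeCl3 in THF at −78 °C should add to the ketone and give 3β-[(tert-butyldimethylsilyl)oxy]-4,4,8α,10β-tetramethyl-9α-[(trimethylsilyl)methyl]-5αH-decalin-6β,9β-diol F5 (either C9 epimer serves). Elimination with KH in THF comes back to the route at 17.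

**Further compounds**
F1 | step 6 | trimethyl[(3-methylbut-2-en-2-yl)oxy]silane | CC(O[Si](C)(C)C)=C(C)C
F2 | step 6 | {[(5R,6S)-5-[(tert-butyldimethylsilyl)oxy]-6-(dimethoxymethyl)-4,6-dimethylcyclohexa-1,3-dien-2-yl]oxy}dimethyl[(3-methylbut-2-en-2-yl)oxy]silane | CC(C)=C(C)O[Si](C)(C)OC=1C=C(C)[C@@H](O[Si](C)(C)C(C)(C)C)[C@@](C)(C(OC)OC)C=1
F3 | step 9 | 3β,6β-dihydroxy-4,4,8,10β-tetramethyl-5αH-decal-1,7-dien-9-one | O[C@@H]1C=C(C)C(=O)[C@@]2(C)C=C[C@H](O)C(C)(C)[C@H]12
F4 | step 9 | 3β,6β-dihydroxy-4,4,8β,10β-tetramethyl-5αH-decalin-9-one | O[C@@H]1C[C@H](C)C(=O)[C@@]2(C)CC[C@H](O)C(C)(C)[C@H]12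
F5 | step 11 | 3β-[(tert-butyldimethylsilyl)oxy]-4,4,8α,10β-tetramethyl-9α-[(trimethylsilyl)methyl]-5αH-decalin-6β,9β-diol | O[C@@H]1C[C@@H](C)[C@@](O)(C[Si](C)(C)C)[C@@]2(C)CC[C@H](O[Si](C)(C)C(C)(C)C)C(C)(C)[C@H]12
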